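The target is read as epiafzelechin-(4β→8)-epigallocatechin. Everything rests on C4 of the upper unit, a methine that carries two phloroglucinol-type rings (C4a of ring A and C8 of the lower ring D) and therefore has the oxidation level of an aldehyde. An open-chain α-benzyloxy-β-aryloxy aldehyde that already holds O1, C2 and C3 is bis-arylated: its tethered 3,5-bis(benzyloxy)phenyl ether closes the upper pyran ring (C4–C4a), and the resulting flavan-4-yl cation is captured by C8 of benzylated epigallocatechin. This forms the interflavan bond and sets C4 stereoconvergently, trans to the C3 oxygen.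

Key step: step 7

Remark: the upper unit is read as 2,3-cis-3,4-trans (2R,3R,4R); flavan-4-ol 13 is expected as a C4-epimer mixture that converges on one cation, so it is drawn without configuration at C4.

**Step 1**
Reactants: 1 (S)-4-benzyloxazolidin-2-one; 2 benzyloxyacetyl chloride
Product: 3 (S)-4-benzyl-3-[2-(benzyloxy)acetyl]oxazolidin-2-one
Conditions: n-BuLi, THF, −78 °C; then 2, −78 → 0 °C
Reagents that add atoms: none
Why: N-acylation of the lithiated oxazolidinone by the acid chloride, with the auxiliary stereocentre untouched.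

**Step 2**
Reactants: 3 (S)-4-benzyl-3-[2-(benzyloxy)acetyl]oxazolidin-2-one; 4 4-(benzyloxy)benzaldehyde
Product: 6 (S)-4-benzyl-3-[(2S,3R)-2-(benzyloxy)-3-[4-(benzyloxy)phenyl]-3-hydroxypropanoyl]oxazolidin-2-one, via Z-dibutylboron enolate 5 (not isolated)
Conditions: Bu2BOTf, Et3N, CH2Cl2, −78 → 0 °C; 4, −78 → 0 °C; then H2O2, pH 7 buffer, MeOH, 0 °C
Reagents that add atoms: none
Why: Evans syn glycolate aldol, in which the Z-boron enolate reacts through a closed Zimmerman–Traxler transition state on the face opposite the auxiliary's benzyl group, so both new centres (2S,3R, syn) are set by the auxiliary and the two oxygens come out already differentiated (α-OBn, free β-OH).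

**Step 3**
Reactants: 6 (S)-4-benzyl-3-[(2S,3R)-2-(benzyloxy)-3-[4-(benzyloxy)phenyl]-3-hydroxypropanoyl]oxazolidin-2-one
Product: 7 (2S,3R)-2-(benzyloxy)-3-[4-(benzyloxy)phenyl]-3-hydroxy-N-methoxy-N-methylpropanamide
Conditions: AlMe3, MeONHMe·HCl, CH2Cl2, −15 → 0 °C; then 0.5 M HCl, 0 °C
Reagents that add atoms: N,O-dimethylhydroxylamine hydrochloride, CNOC.Cl
Why: Weinreb transamination of the imide by the aluminium amide, assisted by the free β-hydroxyl, which releases the auxiliary without touching either stereocentre.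

**Step 4**
Reactants: 7 (2S,3R)-2-(benzyloxy)-3-[4-(benzyloxy)phenyl]-3-hydroxy-N-methoxy-N-methylpropanamide; 8 1-bromo-3,5-bis(benzyloxy)benzene
Product: 9 (2S,3R)-2-(benzyloxy)-3-[3,5-bis(benzyloxy)phenoxy]-3-[4-(benzyloxy)phenyl]-N-methoxy-N-methylpropanamide
Conditions: [(allyl)PdCl]2 (cat.), RockPhos (cat.), Cs2CO3, toluene, 90 °C
Reagents that add atoms: none
Why: Pd-catalysed C–O cross-coupling (Buchwald–Hartwig etherification) of a secondary alcohol with an unhindered aryl bromide, using a bulky biaryl phosphine that favours C–O reductive elimination over β-hydride elimination; the carbinol C–O bond is not broken, so the benzylic centre is retained.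

**Step 5**
Reactants: 9 (2S,3R)-2-(benzyloxy)-3-[3,5-bis(benzyloxy)phenoxy]-3-[4-(benzyloxy)phenyl]-N-methoxy-N-methylpropanamide
Product: 10 (2S,3R)-2-(benzyloxy)-3-[3,5-bis(benzyloxy)phenoxy]-3-[4-(benzyloxy)phenyl]propanal
Conditions: DIBAL-H, THF, −78 °C; aq. Rochelle salt; used crude at once
Reagents that add atoms: none
Why: Partial reduction of the Weinreb amide, whose chelated tetrahedral aluminium intermediate collapses only on work-up, so the α-benzyloxy aldehyde should form without over-reduction and, at low temperature, without epimerisation.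

**Step 6**
Reactants: 11 (−)-epigallocatechin
Product: 12 (2R,3R)-5,7-bis(benzyloxy)-2-[3,4,5-tris(benzyloxy)phenyl]chroman-3-ol (5,7,3',4',5'-penta-O-benzyl-epigallocatechin)
Conditions: BnBr, K2CO3, DMF, 0 °C → rt, argon
Reagents that add atoms: benzyl bromide, BrCc1ccccc1
Why: Williamson etherification in which carbonate deprotonates only the five phenols, so the secondary 3-OH stays free and C2 and C3 are untouched.

**Step 7**
Reactants: 10 (2S,3R)-2-(benzyloxy)-3-[3,5-bis(benzyloxy)phenoxy]-3-[4-(benzyloxy)phenyl]propanal; 12 5,7,3',4',5'-penta-O-benzyl-epigallocatechin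
Product: 14 3,5,7,4'-tetra-O-benzyl-epiafzelechin-(4β→8)-5,7,3',4',5'-penta-O-benzyl-epigallocatechin (upper unit 2R,3R,4R; lower unit 2R,3R), via flavan-4-ol 13 (not isolated)
Conditions: Yb(OTf)3 (20 mol %), CH2Cl2, −20 °C → rt; 10 added slowly to 12 (3 equiv)
Reagents that add atoms: none
Why: Yb(III) activates the α-benzyloxy aldehyde by chelation, the tethered 3,5-bis(benzyloxy)phenyl ether attacks the carbonyl carbon with one of its two equivalent ortho carbons (each activated by three oxygen substituents) to give flavan-4-ol 13, and 13 ionises to the 5,7-dioxygenated flavan-4-yl cation, which C8 of 12 captures in a second Friedel–Crafts alkylation. The closest known reaction types are the acid-catalysed bis-arylation of aldehydes by electron-rich arenes (hydroxyalkylation followed by alkylation) and the Lewis-acid-mediated 4→8 coupling of flavan-4-yl cations with flavan-3-ols. The upper pyran ring closes by C4–C4a bond formation in a 6-exo-trig Friedel–Crafts hydroxyalkylation. The only new stereocentre, C4, is set when the planar cation is captured: the C2 aryl group and the C3 benzyloxy group both lie on the α-face, so 12 should enter from the β-face and give the 3,4-trans (4β, 4R) isomer from either C4 epimer of 13, while C2 and C3 stay as set in step 2. The step needs C8 over C6 selectivity in 12, for which the known preference of 5,7-di-O-benzyl flavan-3-ols is relied on, and capture by 12 instead of by a second A ring, which the excess of 12 and the slow addition of 10 should secure.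

**Step 8**
Reactants: 14 3,5,7,4'-tetra-O-benzyl-epiafzelechin-(4β→8)-5,7,3',4',5'-penta-O-benzyl-epigallocatechin
Product: 15 epiafzelechin-(4β→8)-epigallocatechin (CNP0290824.1)
Conditions: H2 (1 atm), Pd(OH)2/C, THF/MeOH/H2O, rt
Reagents that add atoms: none
Why: Global hydrogenolysis of the nine benzyl ethers under neutral conditions, which in benzylated flavan-3-ol oligomers should leave the benzylic C2–O1 and C4–C8 bonds and all five stereocentres intact.

**Compound list**
1 | (S)-4-benzyloxazolidin-2-one | O=C1N[C@@H](Cc2ccccc2)CO1 | starting material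
2 | benzyloxyacetyl chloride | O=C(Cl)COCc1ccccc1 | starting material
3 | (S)-4-benzyl-3-[2-(benzyloxy)acetyl]oxazolidin-2-one | O=C(COCc1ccccc1)N1[C@@H](Cc2ccccc2)COC1=O | intermediate
4 | 4-(benzyloxy)benzaldehyde | O=Cc1ccc(OCc2ccccc2)cc1 | starting material
5 | Z-dibutylboron enolate of 3 | CCCCB(CCCC)O/C(=C\OCc1ccccc1)N1[C@@H](Cc2ccccc2)COC1=O | intermediate (not isolated)
6 | (S)-4-benzyl-3-[(2S,3R)-2-(benzyloxy)-3-[4-(benzyloxy)phenyl]-3-hydroxypropanoyl]oxazolidin-2-one | c1ccccc1COc1ccc(cc1)[C@@H](O)[C@H](OCc1ccccc1)C(=O)N1[C@@H](Cc2ccccc2)COC1=O | intermediate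
7 | (2S,3R)-2-(benzyloxy)-3-[4-(benzyloxy)phenyl]-3-hydroxy-N-methoxy-N-methylpropanamide | c1ccccc1COc1ccc(cc1)[C@@H](O)[C@H](OCc1ccccc1)C(=O)N(C)OC | intermediate
8 | 1-bromo-3,5-bis(benzyloxy)benzene | Brc1cc(OCc2ccccc2)cc(OCc2ccccc2)c1 | starting material
9 | (2S,3R)-2-(benzyloxy)-3-[3,5-bis(benzyloxy)phenoxy]-3-[4-(benzyloxy)phenyl]-N-methoxy-N-methylpropanamide | c1ccccc1COc1ccc(cc1)[C@@H](Oc1cc(OCc2ccccc2)cc(OCc2ccccc2)c1)[C@H](OCc1ccccc1)C(=O)N(C)OC | intermediate
10 | (2S,3R)-2-(benzyloxy)-3-[3,5-bis(benzyloxy)phenoxy]-3-[4-(benzyloxy)phenyl]propanal | c1ccccc1COc1ccc(cc1)[C@@H](Oc1cc(OCc2ccccc2)cc(OCc2ccccc2)c1)[C@H](OCc1ccccc1)C=O | intermediate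
11 | (−)-epigallocatechin, (2R,3R) | Oc1cc(O)c2c(c1)O[C@H](c1cc(O)c(O)c(O)c1)[C@H](O)C2 | starting material
12 | (2R,3R)-5,7-bis(benzyloxy)-2-[3,4,5-tris(benzyloxy)phenyl]chroman-3-ol | c1c(OCc3ccccc3)cc(OCc3ccccc3)c2c1O[C@H](c1cc(OCc3ccccc3)c(OCc3ccccc3)c(OCc3ccccc3)c1)[C@H](O)C2 | intermediate
13 | (2R,3R)-3,5,7-tris(benzyloxy)-2-[4-(benzyloxy)phenyl]chroman-4-ol, 2,3-cis, both C4 epimers | c1ccccc1COc1ccc([C@H]2Oc3cc(OCc4ccccc4)cc(OCc4ccccc4)c3C(O)[C@H]2OCc2ccccc2)cc1 | intermediate (not isolated)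
14 | 3,5,7,4'-tetra-O-benzyl-epiafzelechin-(4β→8)-5,7,3',4',5'-penta-O-benzyl-epigallocatechin | c1ccccc1COc1ccc([C@H]2Oc3cc(OCc4ccccc4)cc(OCc4ccccc4)c3[C@H](c3c(OCc4ccccc4)cc(OCc4ccccc4)c4c3O[C@H](c3cc(OCc5ccccc5)c(OCc5ccccc5)c(OCc5ccccc5)c3)[C@H](O)C4)[C@H]2OCc2ccccc2)cc1 | intermediate
15 | epiafzelechin-(4β→8)-epigallocatechin (CNP0290824.1) | Oc1ccc([C@H]2Oc3cc(O)cc(O)c3[C@H](c3c(O)cc(O)c4c3O[C@H](c3cc(O)c(O)c(O)c3)[C@H](O)C4)[C@H]2O)cc1 | target

**Step count**
Total: 8 steps. Longest linear sequence: 7 steps (steps 1–5, 7 and 8, from 1).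

**Steps most likely to fail**

1. Step 7. The flavan-4-yl cation may be captured by ring A of the product or of a second molecule (oligomerisation), or the aldehyde may be arylated twice by 12 before the ring closes. Fallback, from 10 back to 14: ring closure and interflavan coupling are separated. Compound 10 would be cyclised with Yb(OTf)3 (cat.) in CH2Cl2 containing a large excess of 2-ethoxyethanol, so that the alcohol traps the cation and gives 3,5,7,4'-tetra-O-benzyl-4β-(2-ethoxyethoxy)epiafzelechin F1. F1 would then be condensed with 12 under TMSOTf in CH2Cl2 at −78 °C, the established 4→8 coupling of a 4-alkoxy flavan, to return to 14.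

2. Step 4. The hindered benzylic palladium alkoxide may undergo β-hydride elimination (oxidation of the carbinol, reduction of 8), reductive elimination may be slow, and the base may induce retro-aldol cleavage. Fallback, from 4 back to 10, replacing steps 1–5: the aryl ether is made by SN2 at carbon instead of coupling at oxygen. Z-selective Horner–Wadsworth–Emmons olefination of 4 with ethyl (diphenoxyphosphoryl)acetate (NaH, THF, −78 °C) should give ethyl (Z)-3-[4-(benzyloxy)phenyl]prop-2-enoate F2. Jacobsen epoxidation with the (S,S)-Mn(salen) catalyst (NaOCl, 4-phenylpyridine N-oxide, CH2Cl2, 0 °C) should give the cis-epoxide ethyl (2S,3S)-3-[4-(benzyloxy)phenyl]oxirane-2-carboxylate F3. Opening at the benzylic carbon with inversion by 3,5-bis(benzyloxy)phenol (Cs2CO3 cat., DMF, 60 °C) should give ethyl (2S,3R)-3-[3,5-bis(benzyloxy)phenoxy]-3-[4-(benzyloxy)phenyl]-2-hydroxypropanoate F4. O-Benzylation (BnBr, Ag2O, CH2Cl2) should give ethyl (2S,3R)-2-(benzyloxy)-3-[3,5-bis(benzyloxy)phenoxy]-3-[4-(benzyloxy)phenyl]propanoate F5, and DIBAL-H (CH2Cl2, −78 °C) returns to 10.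

3. Step 6. Under base the pyrogallol ring may be oxidised by air, ring A may be C-benzylated, and C2 may epimerise through ring opening. Fallback, from 11 back to 12: free phenoxides are never accumulated. Acetylation (Ac2O, pyridine) should give hexa-O-acetyl-epigallocatechin F6. Treatment with BnCl, NaH and water (5 equiv) in DMF at 0 °C → rt cleaves the aryl acetates and benzylates each phenoxide as it forms, giving 3-O-acetyl-5,7,3',4',5'-penta-O-benzyl-epigallocatechin F7. Methanolysis (NaOMe cat., MeOH/THF) returns to 12.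

**Further compounds**
F1 | step 7 | 3,5,7,4'-tetra-O-benzyl-4β-(2-ethoxyethoxy)epiafzelechin (2,3-cis-3,4-trans) | c1ccccc1COc1ccc([C@H]2Oc3cc(OCc4ccccc4)cc(OCc4ccccc4)c3[C@H](OCCOCC)[C@H]2OCc2ccccc2)cc1
F2 | step 4 | ethyl (Z)-3-[4-(benzyloxy)phenyl]prop-2-enoate | CCOC(=O)/C=C\c1ccc(OCc2ccccc2)cc1
F3 | step 4 | ethyl (2S,3S)-3-[4-(benzyloxy)phenyl]oxirane-2-carboxylate (cis) | c1ccccc1COc1ccc(cc1)[C@@H]1O[C@@H]1C(=O)OCC
F4 | step 4 | ethyl (2S,3R)-3-[3,5-bis(benzyloxy)phenoxy]-3-[4-(benzyloxy)phenyl]-2-hydroxypropanoate | c1ccccc1COc1ccc(cc1)[C@@H](Oc1cc(OCc2ccccc2)cc(OCc2ccccc2)c1)[C@H](O)C(=O)OCC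
F5 | step 4 | ethyl (2S,3R)-2-(benzyloxy)-3-[3,5-bis(benzyloxy)phenoxy]-3-[4-(benzyloxy)phenyl]propanoate | c1ccccc1COc1ccc(cc1)[C@@H](Oc1cc(OCc2ccccc2)cc(OCc2ccccc2)c1)[C@H](OCc1ccccc1)C(=O)OCC
F6 | step 6 | hexa-O-acetyl-(−)-epigallocatechin | CC(=O)Oc1cc(OC(C)=O)c2c(c1)O[C@H](c1cc(OC(C)=O)c(OC(C)=O)c(OC(C)=O)c1)[C@H](OC(C)=O)C2
F7 | step 6 | 3-O-acetyl-5,7,3',4',5'-penta-O-benzyl-(−)-epigallocatechin | c1c(OCc3ccccc3)cc(OCc3ccccc3)c2c1O[C@H](c1cc(OCc3ccccc3)c(OCc3ccccc3)c(OCc3ccccc3)c1)[C@H](OC(C)=O)C2
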